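The butenolide is closed last, by ring-closing metathesis that forges its tetrasubstituted C7=C11 alkene (germacranolide numbering: carbocycle C1–C10, lactone O–C6–C7=C11–C12, C13 acetoxymethyl). The step exploits that C7 is exocyclic to the ten-membered ring and that C11 bears C13: both alkene carbons are presented as methylenes, C7=CH2 on the macrocycle and a 2-(acetoxymethyl)acrylate on O6, so the lactone forms without base, with C13–OAc in place and the C4–C5 epoxide next to C6 untouched. The precursor comes from a Sonogashira-joined dienyne that is epoxidised twice, reduced to the Z-alkene and cyclised by a Nozaki–Hiyama–Kishi reaction at C6–C7.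

Key step: step 16

Numbering used below: ring carbons C1–C10; epoxides at C1/C10 and C4/C5; Z-alkene C2=C3; lactone oxygen on C6; 2-methylbutanoate on C8; C11, C12 (C=O) and C13 (CH2OAc) complete the butenolide; C14 is the CH2OH on C10; C15 is the methyl on C4.

Assumption: compounds 4, 6, 12 and 19, the phosphoric acid (S)-TRIP and the D-fructose-derived Shi ketone are taken as purchasable.

Step 1
Reactants: 1 acrolein
Product: 3 2-bromoacrolein (2-bromoprop-2-enal), via 2,3-dibromopropanal 2 (not isolated)
Conditions: Br2, CH2Cl2, −78 → 0 °C; then Et3N, 0 °C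
Reagents that add atoms: bromine BrBr
Why: Electrophilic addition of bromine to the alkene followed by amine-induced E1cB loss of HBr from the α-position is the standard bromination–dehydrobromination route to α-bromo enals, and no stereocentre is involved.

Step 2
Reactants: 3 2-bromoacrolein; 4 allenylboronic acid pinacol ester
Product: 5 (3S)-2-bromohex-1-en-5-yn-3-ol
Conditions: (S)-TRIP [(S)-3,3′-bis(2,4,6-triisopropylphenyl)-1,1′-binaphthyl-2,2′-diyl hydrogen phosphate] (5 mol %), 4 Å molecular sieves, toluene, −20 → 0 °C; aqueous work-up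
Reagents that add atoms: none
Why: Chiral phosphoric acid-catalysed propargylboration (SE2′ addition of the allenylboronate through a six-membered transition state bound to the phosphate) should give the homopropargylic alcohol, the catalyst antipode (S)-TRIP being chosen to direct attack to the Si face of the aldehyde and so set C8 as S.

Step 3
Reactants: 5 (3S)-2-bromohex-1-en-5-yn-3-ol; 6 (2R)-2-methylbutanoic acid
Product: 7 (3S)-2-bromohex-1-en-5-yn-3-yl (2R)-2-methylbutanoate
Conditions: DCC, DMAP (10 mol %), CH2Cl2, 0 °C → rt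
Reagents that add atoms: none
Why: Steglich esterification acylates the secondary alcohol at oxygen, so C8 is retained and the α-branched acid should not racemise under these mild conditions.

Step 4
Reactants: 7 ester
Product: 8 (3S,5Z)-2-bromo-6-[dimethyl(phenyl)silyl]-5-formylhexa-1,5-dien-3-yl (2R)-2-methylbutanoate
Conditions: HSiMe2Ph, CO (15 atm), Rh4(CO)12 (0.5 mol %), toluene, 40 °C
Reagents that add atoms: dimethyl(phenyl)silane C[SiH](C)c1ccccc1; carbon monoxide [C-]#[O+]
Why: Rhodium-catalysed silylformylation of the terminal alkyne adds silicon to the terminal carbon (C1) and the formyl group (C14) to the internal carbon (C10) in a syn fashion, which fixes the C10=C1 geometry with C14 cis to the future C2, while the 2-bromoalkene and the ester are spectators.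

Step 5
Reactants: 8 silyl enal
Product: 9 (3S,5Z)-2-bromo-6-[dimethyl(phenyl)silyl]-5-(hydroxymethyl)hexa-1,5-dien-3-yl (2R)-2-methylbutanoate
Conditions: NaBH4, CeCl3·7H2O, MeOH, −40 °C
Reagents that add atoms: none
Why: Luche 1,2-reduction should convert the enal into the allylic alcohol without touching the ester, the vinylsilane or the alkenyl bromide.

Step 6
Reactants: 9 allylic alcohol
Product: 10 (3S,5Z)-2-bromo-5-{[tert-butyl(dimethyl)silyl]oxymethyl}-6-[dimethyl(phenyl)silyl]hexa-1,5-dien-3-yl (2R)-2-methylbutanoate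
Conditions: TBSCl, imidazole, DMF, 0 °C → rt
Reagents that add atoms: tert-butyl(chloro)dimethylsilane CC(C)(C)[Si](C)(C)Cl
Why: Silylation of the primary allylic alcohol masks the C14 hydroxyl, which has to stay protected until the last step.

Step 7
Reactants: 10 vinylsilane
Product: 11 (3S,5Z)-2-bromo-5-{[tert-butyl(dimethyl)silyl]oxymethyl}-6-iodohexa-1,5-dien-3-yl (2R)-2-methylbutanoate
Conditions: N-iodosuccinimide, (CF3)2CHOH, 0 °C
Reagents that add atoms: N-iodosuccinimide O=C1CCC(=O)N1I
Why: Electrophilic ipso-iododesilylation of the vinylsilane (β-silyl cation, then loss of silicon) proceeds with retention of alkene geometry and should give the iodide with iodine cis to the silyloxymethyl group, the electron-poor 2-bromoalkene not being attacked.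

Step 8
Reactants: 11 alkenyl iodide; 12 (2Z)-3-methylpent-2-en-4-yn-1-ol
Product: 13 (3S,5Z,9Z)-2-bromo-5-{[tert-butyl(dimethyl)silyl]oxymethyl}-11-hydroxy-9-methylundeca-1,5,9-trien-7-yn-3-yl (2R)-2-methylbutanoate
Conditions: Pd(PPh3)2Cl2 (3 mol %), CuI (6 mol %), iPr2NH, THF, rt
Reagents that add atoms: none
Why: Sonogashira coupling joins C1 to C2 with retention of both alkene geometries, the trisubstituted alkenyl iodide reacting with zerovalent palladium at room temperature far faster than the hindered 2-bromoalkene, which is kept for step 13.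

Step 9
Reactants: 13 dienyne
Product: 14 (3S,5Z)-2-bromo-5-{[tert-butyl(dimethyl)silyl]oxymethyl}-8-[(2R,3S)-3-(hydroxymethyl)-2-methyloxiran-2-yl]octa-1,5-dien-7-yn-3-yl (2R)-2-methylbutanoate
Conditions: Ti(OiPr)4 (10 mol %), L-(+)-diisopropyl tartrate (12 mol %), tBuOOH, 4 Å molecular sieves, CH2Cl2, −20 °C
Reagents that add atoms: tert-butyl hydroperoxide CC(C)(C)OO
Why: Sharpless asymmetric epoxidation of the free 3,3-disubstituted Z-allylic alcohol is reagent-controlled, L-(+)-tartrate giving the (4R,5S)-epoxide (the nerol-type sense), while the other trisubstituted alkene, whose allylic oxygen is silylated, is not epoxidised.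

Step 10
Reactants: 14 epoxy alcohol
Product: 15 (2S)-3-bromo-1-[(2S,3R)-2-{[tert-butyl(dimethyl)silyl]oxymethyl}-3-{[(2R,3S)-3-(hydroxymethyl)-2-methyloxiran-2-yl]ethynyl}oxiran-2-yl]but-3-en-2-yl (2R)-2-methylbutanoate
Conditions: D-fructose-derived Shi ketone (30 mol %), KHSO5 (as 2KHSO5·KHSO4·K2SO4), K2CO3, Bu4NHSO4, MeCN/CH2(OMe)2/aqueous borate buffer pH 10.5, 0 °C
Reagents that add atoms: potassium peroxymonosulfate [K+].[O-]S(=O)(=O)OO
Why: Shi epoxidation by the chiral dioxirane attacks the remaining electron-rich trisubstituted enyne alkene through the spiro transition state, the D-fructose-derived catalyst delivering oxygen to the face that gives the (1R,10S)-epoxide (catalyst control), whereas the alkyne and the 2-bromoalkene are inert.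

Step 11
Reactants: 15 bis-epoxy alkyne
Product: 16 (2S)-3-bromo-1-[(2S,3R)-2-{[tert-butyl(dimethyl)silyl]oxymethyl}-3-{(Z)-2-[(2R,3S)-3-(hydroxymethyl)-2-methyloxiran-2-yl]ethenyl}oxiran-2-yl]but-3-en-2-yl (2R)-2-methylbutanoate
Conditions: H2 (1 atm), Pd/CaCO3 poisoned with Pb(OAc)2, quinoline, EtOAc, rt
Reagents that add atoms: none
Why: Lindlar semihydrogenation (syn delivery of hydrogen on the poisoned palladium surface) should turn the alkyne between the two oxiranes into the Z C2=C3 alkene and stop there, leaving the alkenyl bromide and the epoxides intact.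

Step 12
Reactants: 16 epoxy alcohol
Product: 17 (2S)-3-bromo-1-[(2S,3R)-2-{[tert-butyl(dimethyl)silyl]oxymethyl}-3-{(Z)-2-[(2R,3R)-3-formyl-2-methyloxiran-2-yl]ethenyl}oxiran-2-yl]but-3-en-2-yl (2R)-2-methylbutanoate (the changed descriptor at C5 is a priority effect only)
Conditions: Dess–Martin periodinane, NaHCO3, CH2Cl2, 0 °C → rt
Reagents that add atoms: none
Why: Buffered Dess–Martin oxidation should give the α,β-epoxy aldehyde without epimerising C5 or opening either vinyl epoxide.

Step 13
Reactants: 17 bromo aldehyde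
Product: 18 (1R,2Z,4R,5S,6S,8S,10S)-14-{[tert-butyl(dimethyl)silyl]oxy}-1,10:4,5-diepoxy-6-hydroxy-7-methylidene-11,12,13-trinorgermacr-2-en-8-yl (2R)-2-methylbutanoate
Conditions: CrCl2 (8 equiv), NiCl2 (5 mol %), DMSO/THF, 0.003 M, rt → 40 °C
Reagents that add atoms: none
Why: In this Nozaki–Hiyama–Kishi reaction the nickel-catalysed formation of the alkenylchromium species from the 2-bromoalkene and its chemoselective addition to the aldehyde close the ten-membered ring (the Z-alkene and the cis-epoxide pre-bend the chain), and C6 should be set S by Felkin–Anh attack anti to the C5–O bond of the epoxy aldehyde (substrate control).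

Step 14
Reactants: 19 2-(bromomethyl)acrylic acid
Product: 20 2-(acetoxymethyl)acrylic acid
Conditions: NaOAc (3 equiv), AcOH, 60 °C
Reagents that add atoms: sodium acetate CC(=O)[O-].[Na+]
Why: Acetate displaces the allylic bromide (SN2 and SN2′ give the same product), and acetic acid as solvent keeps the carboxylic acid protonated so that it does not alkylate itself.

Step 15
Reactants: 18 macrocyclic alcohol; 20 2-(acetoxymethyl)acrylic acid
Product: 21 (1R,2Z,4R,5S,6S,8S,10S)-6-{[2-(acetoxymethyl)prop-2-enoyl]oxy}-14-{[tert-butyl(dimethyl)silyl]oxy}-1,10:4,5-diepoxy-7-methylidene-11,12,13-trinorgermacr-2-en-8-yl (2R)-2-methylbutanoate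
Conditions: EDC·HCl, DMAP (20 mol %), CH2Cl2, 0 °C → rt
Reagents that add atoms: none
Why: Carbodiimide-mediated acylation of the only free hydroxyl occurs at oxygen with retention at C6 and places the acrylate alkene five atoms away from C7=CH2.

Step 16
Reactants: 21 acrylate of the 7-methylidene macrocycle
Product: 22 14-O-[tert-butyl(dimethyl)silyl] ether of the target
Conditions: second-generation Grubbs catalyst RuCl2(=CHPh)(H2IMes)(PCy3) (15 mol %, in portions), toluene, 0.005 M, 80 °C, argon sparge
Reagents that add atoms: none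
Why: Ring-closing olefin metathesis: the ruthenium methylidene engages one of the two 1,1-disubstituted alkenes (C7=CH2 or the acrylate C11=CH2), the resulting alkylidene adds to the other alkene held five atoms away through the ester, and cycloreversion of the ruthenacyclobutane releases ethene and the C7=C11 bond. The closest known reaction type is the closure of methacrylates of 2-methylidenecycloalkanols to ring-fused tetrasubstituted butenolides. The five-membered lactone (O, C6, C7, C11, C12) is closed as an annulation onto the existing carbocycle in a diene ring-closing mode driven by loss of ethene, and the ten-membered ring is not opened. No stereocentre is created, and C6 and C8, which flank the new alkene, should not epimerise because neither base nor acid is present. The step needs chemoselectivity for the two terminal methylenes over the ring C2=C3 alkene, which is secured by that alkene being internal, cis and flanked by the quaternary C4 and the tertiary C1 epoxide carbons; neutral ruthenium catalysis should also spare C13–OAc and both vinyl epoxides.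

Step 17
Reactants: 22 silyl ether
Product: 23 (1R,2Z,4R,5S,6S,8S,10S)-13-acetoxy-1,10:4,5-diepoxy-14-hydroxy-8-[(2R)-2-methylbutanoyloxy]germacra-2,7(11)-dien-12,6-olide (CNP0108300.1)
Conditions: HF·pyridine, pyridine, THF, 0 °C
Reagents that add atoms: none
Why: Buffered fluoride cleavage of the primary silyl ether should free the C14 hydroxyl without acyl migration, Payne rearrangement or opening of the vinyl epoxides, since neither strong base nor strong acid is present.

Compound list
1 | acrolein | C=CC=O | starting material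
2 | 2,3-dibromopropanal (racemic, not isolated) | O=CC(Br)CBr | intermediate
3 | 2-bromoacrolein | C=C(Br)C=O | intermediate
4 | allenylboronic acid pinacol ester | C=C=CB1OC(C)(C)C(C)(C)O1 | starting material
5 | (3S)-2-bromohex-1-en-5-yn-3-ol | C#CC[C@H](O)C(Br)=C | intermediate
6 | (2R)-2-methylbutanoic acid | CC[C@@H](C)C(=O)O | starting material
7 | (3S)-2-bromohex-1-en-5-yn-3-yl (2R)-2-methylbutanoate | CC[C@@H](C)C(=O)O[C@H](C(Br)=C)CC#C | intermediate
8 | (3S,5Z)-2-bromo-6-[dimethyl(phenyl)silyl]-5-formylhexa-1,5-dien-3-yl (2R)-2-methylbutanoate | CC[C@@H](C)C(=O)O[C@H](C(Br)=C)C/C(C=O)=C/[Si](C)(C)c1ccccc1 | intermediate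
9 | (3S,5Z)-2-bromo-6-[dimethyl(phenyl)silyl]-5-(hydroxymethyl)hexa-1,5-dien-3-yl (2R)-2-methylbutanoate | CC[C@@H](C)C(=O)O[C@H](C(Br)=C)C/C(CO)=C/[Si](C)(C)c1ccccc1 | intermediate
10 | (3S,5Z)-2-bromo-5-{[tert-butyl(dimethyl)silyl]oxymethyl}-6-[dimethyl(phenyl)silyl]hexa-1,5-dien-3-yl (2R)-2-methylbutanoate | CC[C@@H](C)C(=O)O[C@H](C(Br)=C)C/C(CO[Si](C)(C)C(C)(C)C)=C/[Si](C)(C)c1ccccc1 | intermediate
11 | (3S,5Z)-2-bromo-5-{[tert-butyl(dimethyl)silyl]oxymethyl}-6-iodohexa-1,5-dien-3-yl (2R)-2-methylbutanoate | CC[C@@H](C)C(=O)O[C@H](C(Br)=C)C/C(CO[Si](C)(C)C(C)(C)C)=C/I | intermediate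
12 | (2Z)-3-methylpent-2-en-4-yn-1-ol | C#C/C(C)=C\CO | starting material
13 | (3S,5Z,9Z)-2-bromo-5-{[tert-butyl(dimethyl)silyl]oxymethyl}-11-hydroxy-9-methylundeca-1,5,9-trien-7-yn-3-yl (2R)-2-methylbutanoate | CC[C@@H](C)C(=O)O[C@H](C(Br)=C)C/C(CO[Si](C)(C)C(C)(C)C)=C/C#C/C(C)=C\CO | intermediate
14 | (3S,5Z)-2-bromo-5-{[tert-butyl(dimethyl)silyl]oxymethyl}-8-[(2R,3S)-3-(hydroxymethyl)-2-methyloxiran-2-yl]octa-1,5-dien-7-yn-3-yl (2R)-2-methylbutanoate | CC[C@@H](C)C(=O)O[C@H](C(Br)=C)C/C(CO[Si](C)(C)C(C)(C)C)=C/C#C[C@@]1(C)O[C@H]1CO | intermediate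
15 | (2S)-3-bromo-1-[(2S,3R)-2-{[tert-butyl(dimethyl)silyl]oxymethyl}-3-{[(2R,3S)-3-(hydroxymethyl)-2-methyloxiran-2-yl]ethynyl}oxiran-2-yl]but-3-en-2-yl (2R)-2-methylbutanoate | CC[C@@H](C)C(=O)O[C@H](C(Br)=C)C[C@@]1(CO[Si](C)(C)C(C)(C)C)O[C@@H]1C#C[C@@]2(C)O[C@H]2CO | intermediate
16 | (2S)-3-bromo-1-[(2S,3R)-2-{[tert-butyl(dimethyl)silyl]oxymethyl}-3-{(Z)-2-[(2R,3S)-3-(hydroxymethyl)-2-methyloxiran-2-yl]ethenyl}oxiran-2-yl]but-3-en-2-yl (2R)-2-methylbutanoate | CC[C@@H](C)C(=O)O[C@H](C(Br)=C)C[C@@]1(CO[Si](C)(C)C(C)(C)C)O[C@@H]1/C=C\[C@@]2(C)O[C@H]2CO | intermediate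
17 | (2S)-3-bromo-1-[(2S,3R)-2-{[tert-butyl(dimethyl)silyl]oxymethyl}-3-{(Z)-2-[(2R,3R)-3-formyl-2-methyloxiran-2-yl]ethenyl}oxiran-2-yl]but-3-en-2-yl (2R)-2-methylbutanoate | CC[C@@H](C)C(=O)O[C@H](C(Br)=C)C[C@@]1(CO[Si](C)(C)C(C)(C)C)O[C@@H]1/C=C\[C@@]2(C)O[C@H]2C=O | intermediate
18 | (1R,2Z,4R,5S,6S,8S,10S)-14-{[tert-butyl(dimethyl)silyl]oxy}-1,10:4,5-diepoxy-6-hydroxy-7-methylidene-11,12,13-trinorgermacr-2-en-8-yl (2R)-2-methylbutanoate | CC[C@@H](C)C(=O)O[C@H]1C[C@@]2(CO[Si](C)(C)C(C)(C)C)O[C@@H]2/C=C\[C@@]2(C)O[C@H]2[C@@H](O)C1=C | intermediate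
19 | 2-(bromomethyl)acrylic acid | C=C(CBr)C(=O)O | starting material
20 | 2-(acetoxymethyl)acrylic acid | C=C(COC(C)=O)C(=O)O | intermediate
21 | (1R,2Z,4R,5S,6S,8S,10S)-6-{[2-(acetoxymethyl)prop-2-enoyl]oxy}-14-{[tert-butyl(dimethyl)silyl]oxy}-1,10:4,5-diepoxy-7-methylidene-11,12,13-trinorgermacr-2-en-8-yl (2R)-2-methylbutanoate | CC[C@@H](C)C(=O)O[C@H]1C[C@@]2(CO[Si](C)(C)C(C)(C)C)O[C@@H]2/C=C\[C@@]2(C)O[C@H]2[C@@H](OC(=O)C(=C)COC(C)=O)C1=C | intermediate
22 | 14-O-[tert-butyl(dimethyl)silyl] ether of the target | CC[C@@H](C)C(=O)O[C@H]1C[C@@]2(CO[Si](C)(C)C(C)(C)C)O[C@@H]2/C=C\[C@@]2(C)O[C@H]2[C@H]2OC(=O)C(COC(C)=O)=C12 | intermediate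
23 | (1R,2Z,4R,5S,6S,8S,10S)-13-acetoxy-1,10:4,5-diepoxy-14-hydroxy-8-[(2R)-2-methylbutanoyloxy]germacra-2,7(11)-dien-12,6-olide | CC[C@@H](C)C(=O)O[C@H]1C[C@@]2(CO)O[C@@H]2/C=C\[C@@]2(C)O[C@H]2[C@H]2OC(=O)C(COC(C)=O)=C12 | target

Total step count: 17. Longest linear sequence: 16 steps (steps 1–13 and 15–17, from acrolein); step 14 is a one-step side branch.

Steps most likely to fail

1. Step 16 (ring-closing metathesis). Loading of ruthenium onto either hindered 1,1-disubstituted alkene may be so slow that catalyst decay or ring-opening at C2=C3 outruns closure. The fallback sets out from 18 and comes back at 22; it is a relay ring-closing metathesis, in which a sacrificial diene arm delivers the carbene to C11. tert-Butyl acrylate and hex-5-enal would be joined by a Morita–Baylis–Hillman reaction (DABCO) to tert-butyl 3-hydroxy-2-methylideneoct-7-enoate F1. Acetylation (Ac2O, pyridine, DMAP) would give tert-butyl 3-acetoxy-2-methylideneoct-7-enoate F2. DABCO in THF at reflux should move the acetate to the primary position by two SN2′ steps and give tert-butyl (2E)-2-(acetoxymethyl)octa-2,7-dienoate F3. CF3CO2H in CH2Cl2 would free (2E)-2-(acetoxymethyl)octa-2,7-dienoic acid F4. Esterification of 18 with F4 (EDC·HCl, DMAP) would give the 6-O-[(2E)-2-(acetoxymethyl)octa-2,7-dienoyl] relay ester F5. The second-generation Grubbs catalyst should initiate at the unhindered terminal alkene of the arm, expel cyclopentene and so be placed on C11, from where closure onto C7=CH2 gives 22.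

2. Step 13 (Nozaki–Hiyama–Kishi macrocyclisation). Ring constraints may override Felkin control, so that the alkenylchromium species adds to the wrong face of the aldehyde. The fallback sets out from 17 and comes back at 21. If the cyclisation gives mainly the C6 epimer, the (6R)-configured epimer of alcohol 18 F6, this alcohol is not discarded. Mitsunobu esterification of it with acid 20 (PPh3, diisopropyl azodicarboxylate, THF, 0 °C) should invert C6 and give 21 directly. Any (6S)-alcohol 18 formed alongside goes through step 15 as planned.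

3. Step 2 (catalytic asymmetric propargylboration). Enantioface discrimination may be poor on the small, very electrophilic α-bromo enal, with uncatalysed background addition. The fallback sets out from 3 and comes back at 5. A zinc-mediated Barbier reaction of 3 with propargyl bromide (Zn, THF/aqueous NH4Cl) would give racemic 2-bromohex-1-en-5-yn-3-ol F7. Enzymatic kinetic resolution with a lipase (Burkholderia cepacia lipase, vinyl acetate, tert-butyl methyl ether) should acetylate the R enantiomer to (3R)-2-bromohex-1-en-5-yn-3-yl acetate F8 and leave 5, which is separated and carried on.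

Further compounds
F1 | step 16 | tert-butyl 3-hydroxy-2-methylideneoct-7-enoate | C=CCCCC(O)C(=C)C(=O)OC(C)(C)C
F2 | step 16 | tert-butyl 3-acetoxy-2-methylideneoct-7-enoate | C=CCCCC(OC(C)=O)C(=C)C(=O)OC(C)(C)C
F3 | step 16 | tert-butyl (2E)-2-(acetoxymethyl)octa-2,7-dienoate | C=CCCC/C=C(\COC(C)=O)C(=O)OC(C)(C)C
F4 | step 16 | (2E)-2-(acetoxymethyl)octa-2,7-dienoic acid | C=CCCC/C=C(\COC(C)=O)C(=O)O
F5 | step 16 | 6-O-[(2E)-2-(acetoxymethyl)octa-2,7-dienoyl] relay ester | CC[C@@H](C)C(=O)O[C@H]1C[C@@]2(CO[Si](C)(C)C(C)(C)C)O[C@@H]2/C=C\[C@@]2(C)O[C@H]2[C@@H](OC(=O)/C(COC(C)=O)=C/CCCC=C)C1=C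
F6 | step 13 | (6R)-configured epimer of alcohol 18 | CC[C@@H](C)C(=O)O[C@H]1C[C@@]2(CO[Si](C)(C)C(C)(C)C)O[C@@H]2/C=C\[C@@]2(C)O[C@H]2[C@H](O)C1=C
F7 | step 2 | racemic 2-bromohex-1-en-5-yn-3-ol | C#CCC(O)C(Br)=C
F8 | step 2 | (3R)-2-bromohex-1-en-5-yn-3-yl acetate | C#CC[C@@H](OC(C)=O)C(Br)=C
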